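The readings stem from a simulated flask with made-up constants; noise was put on by code.

The first constant I want is what a degree is worth in these flasks, and the runs give it before anything else.

| flask | starting material | reagent | second substrate | temperature | remark | time |
|---|---|---|---|---|---|---|
| epsilon | 0.050 M | 0.50 equiv | 1 equiv | 20 °C | run made earlier |  |
| zeta | 0.050 M | 0.50 equiv | 0.67 equiv | 31 °C | run made earlier |  |
| eta | 0.050 M | 0.50 equiv | 1.5 equiv | 20 °C | run made earlier |  |
| theta | 0.025 M | 0.50 equiv | 1 equiv | 31 °C | run made earlier |  |
| oak | 0.050 M (fed, over 40 min) | 0.500 equiv | 1.00 equiv | 25 °C | all else is in the flask from the start; the feed brings no volume worth counting | 1.0 h |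
| birch | 0.050 M | 0.500 equiv (fed, over 40 min) | 1.00 equiv | 25 °C | all else is in the flask from the start; the feed brings no volume worth counting | 1.0 h |
| ash | 0.050 M | 0.500 equiv | 1.00 equiv | 25 °C | everything together at the start | 1.0 h |
| elm | 0.050 M | 0.500 equiv (fed, over 40 min) | 1.00 equiv |  | the addition at −15 °C, then warmed to 25 °C; the feed brings no volume worth counting | 1.0 h |

| run | time / min | target / % | starting material / % |
|---|---|---|---|
| epsilon | 3.00 | 1.9 | 97.0 |
| epsilon | 5.00 | 3.5 | 95.1 |
| epsilon | 10.0 | 5.4 | 89.1 |
| epsilon | 20.0 | 10.2 | 82.2 |
| epsilon | 40.0 | 16.2 | 73.0 |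
| zeta | 8.00 | 9.3 | 84.6 |
| zeta | 15.0 | 13.3 | 77.0 |
| zeta | 20.0 | 15.9 | 72.1 |
| zeta | 30.0 | 19.4 | 66.3 |
| zeta | 40.0 | 22.6 | 61.9 |
| eta | 8.00 | 4.7 | 89.8 |
| eta | 15.0 | 8.7 | 83.6 |
| eta | 20.0 | 9.3 | 80.7 |
| eta | 30.0 | 11.7 | 74.6 |
| eta | 40.0 | 15.1 | 69.9 |
| theta | 8.00 | 4.5 | 91.3 |
| theta | 15.0 | 7.5 | 84.1 |
| theta | 20.0 | 11.0 | 80.7 |
| theta | 30.0 | 12.5 | 74.6 |
| theta | 40.0 | 15.6 | 71.3 |

(each reading ± 0.5 percentage points)

- which flask leads in amount of target, in percent of the starting material charged ("all alike" within 1.5 percentage points) (oak / birch / ash / elm / all alike)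
- how much target is there at the end, in percent of the starting material charged: oak
- how much target is there at the end, in percent of the starting material charged: birch
- how much target is there at the end, in percent of the starting material charged: ash
- how much target is there at the end, in percent of the starting material charged: elm

- the numbers in the tables scatter by 0.5 percentage points (one standard deviation)

Theta runs at half the concentration of epsilon and 11.0 K hotter, yet at 40.0 min epsilon reads 16.2% of target and theta 15.6%, so in these two runs that step of temperature cancels the halving. I take it as a doubling, and in epsilon and eta, at 16.2% and 15.1%, the second substrate barely moves the target.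

So I count warm minutes: each minute is weighted by its concentration against 0.050 M and by that doubling against 25 °C. A minute at 31 °C is worth

1.46

and a minute at −15 °C is worth

0.0804

Over a feed of 40 min the amount delivered averages half of the charge, though what stands in the flask is lower by whatever has already reacted, so I weight the fed stretch by the delivered amount as a rough count and set out the ladder on it, shortest first. Elm's cold stretch gives

1.61 min

and elm as a whole, with its warm remainder, gives

21.6 min

This sum is elm's warm minutes. Oak and birch each give

40.0 min

and ash has its full 60 min.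

Now I read the target off the runs at equal warm minutes. Theta at 30.0 min has 21.9 min, close to elm, so elm should reach about 12.5%. Zeta at 40.0 min has 58.4 min, close to ash, so ash should reach about 22.6%. Oak and birch fall between zeta's 20.0 min and 30.0 min, at 15.9% to 19.4%, though the reagent, the limiting reagent at 0.500 equiv, need not be spent alike in both.

The forecast names ash and gives oak 14%, birch 18.5%, ash 22.5% and elm 14%, which is more than my elm, holding that elm “barely reacts when cold”.

The flasks give oak 15.8%, at the foot of my band, birch 18.1%, ash 22.0% and elm 13.1%, so ash leads.

    2 second substrate → self-condensation product (k = 0.00550 L mol⁻¹ s⁻¹, Ea = 48.0 kJ mol⁻¹)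
    starting material + second substrate → cross product (k = 0.00290 L mol⁻¹ s⁻¹, Ea = 64.0 kJ mol⁻¹)
    starting material + reagent → target (k = 0.00650 L mol⁻¹ s⁻¹, Ea = 47.0 kJ mol⁻¹)
    second substrate + reagent → second product (k = 0.00710 L mol⁻¹ s⁻¹, Ea = 61.0 kJ mol⁻¹)
    (constants at 25 °C)

The neighbour is elm again at 0.20 M of starting material, with the equivalents held, and its warm minutes grow with the concentration:

86.4 min

That is more than ash's 60 min and less than the 116 min at which ash, left longer, has moved by 5 points. So I look for a target above ash's 22.0% by less than those points. The neighbouring flask ends with 26.4% of target.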